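**Strategy**

Everything rests on the bond from C2 of the pyranone ring to C1′ of the hydroquinone ring. At the chromone oxidation level the unit O1–C2=C3–C4=O is an enone with C2 as its β-carbon, so a rhodium-catalysed enantioselective 1,4-addition of a benzyl-protected arylboronic acid to a 5-benzyloxy-3,6,7-trimethoxychromone joins both halves and sets C2 by ligand control. C3, α to the C4 ketone and bearing the methoxy group, emerges as an epimer mixture that base funnels into the 2,3-trans (diequatorial) isomer, so one catalyst-controlled centre secures both. The precursor is a flat, achiral 3-methoxychromone; hydrogenolysis of three benzyl ethers finishes the synthesis.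

Key step: step 8

Assumption: the Rh/(S)-biaryl bisphosphine catalyst is taken to deliver the aryl group to the Re face of C2 of the chromone (priorities O1 > C3 > H), the same spatial sense in which (S)-BINAP-type ligands arylate 2-cyclohexenone; if the sense proves opposite, the (R)-ligand is used with nothing else changed.

Remark: flavanone numbering is used throughout (O1, C2, C3, C4 in the pyranone ring; primed numbers in the hydroquinone ring). The target is the 2,3-trans (2R,3R) isomer.

**Route**

Step 1
Reactants: 1 3,4,5-trimethoxyphenol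
Product: 2 1-(6-hydroxy-2,3,4-trimethoxyphenyl)-2-methoxyethan-1-one
Conditions: MeOCH2CO2H (1.2 equiv), BF3·OEt2 (promoter and solvent), 75 °C; aq. NaOAc work-up
Reagents that add atoms: methoxyacetic acid COCC(=O)O
Why: BF3-mediated Friedel–Crafts C-acylation of a highly activated phenol ortho to the OH group; the two ortho positions are equivalent and the para position is blocked.

Step 2
Reactants: 2 1-(6-hydroxy-2,3,4-trimethoxyphenyl)-2-methoxyethan-1-one
Product: 4 3,5,6,7-tetramethoxy-4H-chromen-4-one, via enaminone 3 (not isolated)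
Conditions: DMF-DMA (3 equiv), toluene, 100 °C; then conc. HCl (cat.), CH2Cl2, 40 °C
Reagents that add atoms: N,N-dimethylformamide dimethyl acetal COC(OC)N(C)C
Why: Condensation at the ketone methylene gives the enaminone, and acid-promoted addition–elimination of the phenol OH with loss of dimethylamine closes the pyranone ring (standard enaminone chromone synthesis).

Step 3
Reactants: 4 3,5,6,7-tetramethoxy-4H-chromen-4-one
Product: 5 5-hydroxy-3,6,7-trimethoxy-4H-chromen-4-one
Conditions: BCl3 (1.5 equiv), CH2Cl2, −78 → 0 °C; H2O work-up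
Reagents that add atoms: none
Why: Chelation-controlled demethylation: boron bridges the C4 carbonyl and the peri 5-methoxy oxygen in a six-membered chelate, so chloride should remove only that methyl group at low temperature.

Step 4
Reactants: 5 5-hydroxy-3,6,7-trimethoxy-4H-chromen-4-one
Product: 6 5-(benzyloxy)-3,6,7-trimethoxy-4H-chromen-4-one
Conditions: BnBr (1.5 equiv), K2CO3, TBAI (cat.), DMF, 60 °C
Reagents that add atoms: benzyl bromide BrCc1ccccc1
Why: Williamson ether synthesis; warming in DMF overcomes the hydrogen bond of the 5-OH to the carbonyl, and the benzyl cap removes the acidic phenol before the base-mediated part of the key step.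

Step 5
Reactants: 7 2-methoxybenzene-1,4-diol
Product: 8 1,4-bis(benzyloxy)-2-methoxybenzene
Conditions: BnBr (2.4 equiv), K2CO3 (3 equiv), DMF, rt → 50 °C, under Ar
Reagents that add atoms: benzyl bromide BrCc1ccccc1
Why: Double Williamson ether synthesis; exclusion of air prevents oxidation of the hydroquinone to the quinone.

Step 6
Reactants: 8 1,4-bis(benzyloxy)-2-methoxybenzene
Product: 9 1,4-bis(benzyloxy)-2-bromo-5-methoxybenzene
Conditions: NBS (1.05 equiv), MeCN, 0 °C → rt
Reagents that add atoms: N-bromosuccinimide O=C1CCC(=O)N1Br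
Why: Electrophilic aromatic bromination at the position para to the methoxy group and ortho to a benzyloxy group, the most activated unhindered site of a 1,2,4-trialkoxybenzene.

Step 7
Reactants: 9 1,4-bis(benzyloxy)-2-bromo-5-methoxybenzene
Product: 12 [2,5-bis(benzyloxy)-4-methoxyphenyl]boronic acid, via aryllithium 10 (not isolated), via diisopropyl arylboronate 11 (not isolated)
Conditions: n-BuLi (1.1 equiv), THF, −78 °C; B(OiPr)3 (1.5 equiv), −78 °C → rt; 1 M HCl
Reagents that add atoms: triisopropyl borate CC(C)OB(OC(C)C)OC(C)C; water O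
Why: Bromine–lithium exchange at −78 °C is faster than any reaction at the benzyl ethers, the aryllithium is trapped by the borate, and mild acid hydrolysis gives the boronic acid.

Step 8
Reactants: 6 5-(benzyloxy)-3,6,7-trimethoxy-4H-chromen-4-one; 12 [2,5-bis(benzyloxy)-4-methoxyphenyl]boronic acid
Product: 14 (2R,3R)-5-(benzyloxy)-2-[2,5-bis(benzyloxy)-4-methoxyphenyl]-3,6,7-trimethoxy-2,3-dihydro-4H-chromen-4-one, via C3-epimer mixture 13 (not isolated)
Conditions: [Rh(OH)(cod)]2 (2.5 mol %), (S)-MeO-F12-BIPHEP [(S)-6,6′-dimethoxy-2,2′-bis(bis(3,4,5-trifluorophenyl)phosphino)biphenyl] (5.5 mol %), 12 (2.5 equiv, in portions), dioxane/H2O 10:1, 50 °C; then aq. wash, DBU (0.2 equiv), toluene, 0 °C → rt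
Reagents that add atoms: none
Why: Transmetalation of 12 to Rh(I)–OH gives an aryl–rhodium species that inserts the C2=C3 bond of 6 with the aryl group going to the β-carbon C2 on its Re face, and hydrolysis of the rhodium oxa-π-allyl (enolate) releases the chromanone and regenerates Rh–OH. The closest known reaction is the rhodium-catalysed asymmetric 1,4-addition of arylboronic acids to chromones to give flavanones (Hayashi–Miyaura reaction); no ring is closed. C2 is controlled by the chiral bisphosphine, which differentiates the two faces of the planar chromone in the insertion. C3 is formed without control on protonation and is then equilibrated by catalytic DBU through the C3–C4 enolate to the trans isomer, in which the C2 aryl and the C3 methoxy group are both equatorial, so both C3 epimers should converge on (2R,3R) while the non-acidic C2–H centre stays fixed. The step needs 1,4- over 1,2-addition, insertion into a trisubstituted enone that carries an α-methoxy group, and no retro-oxa-Michael opening of the C2–O1 bond that would scramble C2; the electron-poor ligand (fast insertion at moderate temperature), the excess of 12, the benzyl cap on the 5-OH and the use of only catalytic amidine base at low temperature are meant to secure this.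

Step 9
Reactants: 14 (2R,3R)-5-(benzyloxy)-2-[2,5-bis(benzyloxy)-4-methoxyphenyl]-3,6,7-trimethoxy-2,3-dihydro-4H-chromen-4-one
Product: 15 (2R,3R)-2-(2,5-dihydroxy-4-methoxyphenyl)-5-hydroxy-3,6,7-trimethoxy-2,3-dihydro-4H-chromen-4-one
Conditions: H2 (1 atm), 10% Pd/C, degassed EtOAc, rt; filtration and concentration under Ar
Reagents that add atoms: none
Why: Catalytic hydrogenolysis of the three primary benzyl aryl ethers should be faster than cleavage of the cyclic secondary benzylic C2–O1 bond, and the neutral conditions leave C2, C3 and the air-sensitive hydroquinone untouched.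

**Compound list**

1 | 3,4,5-trimethoxyphenol | COc1cc(O)cc(OC)c1OC | starting material
2 | 1-(6-hydroxy-2,3,4-trimethoxyphenyl)-2-methoxyethan-1-one | COCC(=O)c1c(O)cc(OC)c(OC)c1OC | intermediate
3 | 3-(dimethylamino)-1-(6-hydroxy-2,3,4-trimethoxyphenyl)-2-methoxyprop-2-en-1-one (enaminone, alkene geometry not defined; not isolated) | COC(=CN(C)C)C(=O)c1c(O)cc(OC)c(OC)c1OC | intermediate
4 | 3,5,6,7-tetramethoxy-4H-chromen-4-one | COc1coc2cc(OC)c(OC)c(OC)c2c1=O | intermediate
5 | 5-hydroxy-3,6,7-trimethoxy-4H-chromen-4-one | COc1coc2cc(OC)c(OC)c(O)c2c1=O | intermediate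
6 | 5-(benzyloxy)-3,6,7-trimethoxy-4H-chromen-4-one | COc1coc2cc(OC)c(OC)c(OCc3ccccc3)c2c1=O | intermediate
7 | 2-methoxybenzene-1,4-diol (methoxyhydroquinone) | COc1cc(O)ccc1O | starting material
8 | 1,4-bis(benzyloxy)-2-methoxybenzene | COc1cc(OCc2ccccc2)ccc1OCc1ccccc1 | intermediate
9 | 1,4-bis(benzyloxy)-2-bromo-5-methoxybenzene | COc1cc(OCc2ccccc2)c(Br)cc1OCc1ccccc1 | intermediate
10 | [2,5-bis(benzyloxy)-4-methoxyphenyl]lithium (not isolated) | COc1cc(OCc2ccccc2)c([Li])cc1OCc1ccccc1 | intermediate
11 | diisopropyl [2,5-bis(benzyloxy)-4-methoxyphenyl]boronate (not isolated) | COc1cc(OCc2ccccc2)c(B(OC(C)C)OC(C)C)cc1OCc1ccccc1 | intermediate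
12 | [2,5-bis(benzyloxy)-4-methoxyphenyl]boronic acid | COc1cc(OCc2ccccc2)c(B(O)O)cc1OCc1ccccc1 | intermediate
13 | (2R)-5-(benzyloxy)-2-[2,5-bis(benzyloxy)-4-methoxyphenyl]-3,6,7-trimethoxy-2,3-dihydro-4H-chromen-4-one as a mixture of C3 epimers (not isolated) | COc1cc(OCc2ccccc2)c([C@H]2Oc3cc(OC)c(OC)c(OCc4ccccc4)c3C(=O)C2OC)cc1OCc1ccccc1 | intermediate
14 | (2R,3R)-5-(benzyloxy)-2-[2,5-bis(benzyloxy)-4-methoxyphenyl]-3,6,7-trimethoxy-2,3-dihydro-4H-chromen-4-one (2,3-trans) | COc1cc(OCc2ccccc2)c([C@H]2Oc3cc(OC)c(OC)c(OCc4ccccc4)c3C(=O)[C@@H]2OC)cc1OCc1ccccc1 | intermediate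
15 | (2R,3R)-2-(2,5-dihydroxy-4-methoxyphenyl)-5-hydroxy-3,6,7-trimethoxy-2,3-dihydro-4H-chromen-4-one (2,3-trans) | COc1cc(O)c([C@H]2Oc3cc(OC)c(OC)c(O)c3C(=O)[C@@H]2OC)cc1O | target

**Step count**

Total steps: 9. Longest linear sequence: 6 (steps 1, 2, 3, 4, 8, 9).

**Steps most likely to fail**

Step 8. The aryl–rhodium insertion into the trisubstituted, α-methoxy-substituted enone may be too slow, so that protodeboronation of the electron-rich, ortho-substituted boronic acid outruns the addition. The C2 configuration may also erode through ring opening during the C3 equilibration. The fallback performs the asymmetric conjugate addition on a chromone without the C3 substituent and introduces the 3-methoxy group afterwards. It sets out from 1 and 12 and comes back at 14.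
- Compound 1 is acetylated (AcOH, BF3·OEt2) to 1-(6-hydroxy-2,3,4-trimethoxyphenyl)ethan-1-one F1.
- DMF-DMA converts it into (E)-3-(dimethylamino)-1-(6-hydroxy-2,3,4-trimethoxyphenyl)prop-2-en-1-one F2, which acid closes to 5,6,7-trimethoxy-4H-chromen-4-one F3.
- BCl3 gives 5-hydroxy-6,7-dimethoxy-4H-chromen-4-one F4, and benzylation gives 5-(benzyloxy)-6,7-dimethoxy-4H-chromen-4-one F5.
- Rhodium-catalysed addition of 12 under the conditions of step 8, without the DBU stage, should give (2S)-5-(benzyloxy)-2-[2,5-bis(benzyloxy)-4-methoxyphenyl]-6,7-dimethoxy-2,3-dihydro-4H-chromen-4-one F6.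
- Soft enolisation (TMSOTf, Et3N, CH2Cl2, 0 °C) gives (2S)-5-(benzyloxy)-2-[2,5-bis(benzyloxy)-4-methoxyphenyl]-6,7-dimethoxy-4-[(trimethylsilyl)oxy]-2H-chromene F7.
- Rubottom oxidation (m-CPBA, NaHCO3, CH2Cl2, −20 °C), anti to the C2 aryl group, leads to (2R,3R)-5-(benzyloxy)-2-[2,5-bis(benzyloxy)-4-methoxyphenyl]-6,7-dimethoxy-3-[(trimethylsilyl)oxy]-2,3-dihydro-4H-chromen-4-one F8.
- Citric acid in MeOH cleaves the silyl ether to (2R,3R)-5-(benzyloxy)-2-[2,5-bis(benzyloxy)-4-methoxyphenyl]-3-hydroxy-6,7-dimethoxy-2,3-dihydro-4H-chromen-4-one F9.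
- Non-basic O-methylation (MeOTf, 2,6-di-tert-butyl-4-methylpyridine, CH2Cl2) gives 14.

Step 9. Hydrogenolytic opening of the pyranone ring at the doubly activated benzylic C2–O1 bond, or reduction of the aryl ketone, may compete with removal of the three benzyl groups, and the hydroquinone may oxidise during isolation. The fallback replaces reductive cleavage on palladium by Lewis-acid debenzylation with a cation scavenger. It sets out from 14 and comes back at 15: BCl3 and pentamethylbenzene in CH2Cl2 at −78 °C, quenched cold with MeOH, should remove the three benzyl groups without hydrogen and without new intermediates.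

Step 3. Regiocontrol in the demethylation may be lost, with the neighbouring 6-methoxy group cleaved as well once boron is bound at O5. The fallback gives up mono-selectivity and restores the pattern by selective alkylation. It sets out from 4 and comes back at 5. Exhaustive chelation-relayed cleavage (excess AlCl3, MeCN, 60 °C) gives 5,6-dihydroxy-3,7-dimethoxy-4H-chromen-4-one F10. Methylation with Me2SO4 (1.05 equiv) and K2CO3 in acetone at rt should then occur at the 6-OH only, because the 5-OH is hydrogen-bonded to the carbonyl, and this gives 5.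

**Further compounds**

F1 | step 8 | 1-(6-hydroxy-2,3,4-trimethoxyphenyl)ethan-1-one | CC(=O)c1c(O)cc(OC)c(OC)c1OC
F2 | step 8 | (E)-3-(dimethylamino)-1-(6-hydroxy-2,3,4-trimethoxyphenyl)prop-2-en-1-one | CN(C)/C=C/C(=O)c1c(O)cc(OC)c(OC)c1OC
F3 | step 8 | 5,6,7-trimethoxy-4H-chromen-4-one | COc1cc2occc(=O)c2c(OC)c1OC
F4 | step 8 | 5-hydroxy-6,7-dimethoxy-4H-chromen-4-one | COc1cc2occc(=O)c2c(O)c1OC
F5 | step 8 | 5-(benzyloxy)-6,7-dimethoxy-4H-chromen-4-one | COc1cc2occc(=O)c2c(OCc2ccccc2)c1OC
F6 | step 8 | (2S)-5-(benzyloxy)-2-[2,5-bis(benzyloxy)-4-methoxyphenyl]-6,7-dimethoxy-2,3-dihydro-4H-chromen-4-one | COc1cc(OCc2ccccc2)c([C@H]2Oc3cc(OC)c(OC)c(OCc4ccccc4)c3C(=O)C2)cc1OCc1ccccc1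
F7 | step 8 | (2S)-5-(benzyloxy)-2-[2,5-bis(benzyloxy)-4-methoxyphenyl]-6,7-dimethoxy-4-[(trimethylsilyl)oxy]-2H-chromene | COc1cc(OCc2ccccc2)c([C@H]2Oc3cc(OC)c(OC)c(OCc4ccccc4)c3C(O[Si](C)(C)C)=C2)cc1OCc1ccccc1
F8 | step 8 | (2R,3R)-5-(benzyloxy)-2-[2,5-bis(benzyloxy)-4-methoxyphenyl]-6,7-dimethoxy-3-[(trimethylsilyl)oxy]-2,3-dihydro-4H-chromen-4-one | COc1cc(OCc2ccccc2)c([C@H]2Oc3cc(OC)c(OC)c(OCc4ccccc4)c3C(=O)[C@@H]2O[Si](C)(C)C)cc1OCc1ccccc1
F9 | step 8 | (2R,3R)-5-(benzyloxy)-2-[2,5-bis(benzyloxy)-4-methoxyphenyl]-3-hydroxy-6,7-dimethoxy-2,3-dihydro-4H-chromen-4-one | COc1cc(OCc2ccccc2)c([C@H]2Oc3cc(OC)c(OC)c(OCc4ccccc4)c3C(=O)[C@@H]2O)cc1OCc1ccccc1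
F0 | step 9 | none | none
F10 | step 3 | 5,6-dihydroxy-3,7-dimethoxy-4H-chromen-4-one | COc1coc2cc(OC)c(O)c(O)c2c1=O
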